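Remark: the β-triketone and acylphloroglucinol compounds are rapidly equilibrating tautomer mixtures and are drawn in the enol form of the target SMILES; the target has no stereocenter, so no step has to set one.

**Retrosynthetic overview**
1. Rings: A = the 4,4-dimethylcyclohexadienone (β-triketone) ring with one butanoyl group, B = the central butanoylphloroglucinol, C = the methoxy ring. Both ring–CH2–ring bonds are cut as Michael additions to methylene-quinoid acceptors: ring C (21) from the A–B dimer 20, then ring B (18) from the ring A sulfone 16.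
2. Ring A is built de novo. Its last bond is C4–C5 (C4 = C(CH3)2, C5 = the oxygen-bearing carbon next to the CH2-bearing C6), closed by 6π-electrocyclization of a dienylketene formed in one operation from cyclobutenone 4 and ynol ether 7.
3. Enabling feature: C4 of ring A carries two methyl groups and no hydrogen and lies between two oxygen-bearing sp2 carbons, so a ketene electrocyclization ending on it must stop at the cyclohexadienone and cannot tautomerize to a phenol. The 1,3,5-oxygen pattern of ring A is the ketene oxygen plus the two ynol-ether oxygens, and the alkyne substituent CH2SPh becomes the A–B methylene bridge.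
4. Order of ring formation: four-membered ring (step 1), then ring A (step 3); rings B and C come from phloroglucinol (steps 7 and 9) and are attached in steps 8 and 10.

Key step: step 3

**Step 1**
Reactants: 1 isobutyryl chloride; 2 ethoxyacetylene
Product: 4 3-ethoxy-4,4-dimethylcyclobut-2-en-1-one, via dimethylketene 3 (not isolated)
Conditions: Et3N (1.2 equiv), 2 (1.5 equiv, solution in hexanes), Et2O, 0 °C → rt, slow addition of 1; filtration, distillation
Reagents that add atoms: none
Why: Dehydrochlorination gives dimethylketene, which should be captured in situ by the electron-rich ynol ether in a regioselective ketene–alkyne [2+2] cycloaddition (alkyne CH carbon to the ketene carbonyl carbon), the standard entry to 3-alkoxycyclobutenones.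

**Step 2**
Reactants: 2 ethoxyacetylene; 5 chloromethyl phenyl sulfide
Product: 7 [(3-ethoxyprop-2-yn-1-yl)sulfanyl]benzene, via lithium ethoxyacetylide 6 (not isolated)
Conditions: n-BuLi, THF, −78 °C; then 5, DMPU, −78 → 0 °C
Reagents that add atoms: none
Why: Deprotonation of the terminal ynol ether and SN2 alkylation of the lithium acetylide by the highly reactive α-chloro sulfide (acetylide alkylation) should install the future bridging CH2 carbon with a sulfur handle that is not a leaving group until it is oxidized.

**Step 3**
Reactants: 4 3-ethoxy-4,4-dimethylcyclobut-2-en-1-one; 7 [(3-ethoxyprop-2-yn-1-yl)sulfanyl]benzene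
Product: 11 3,5-diethoxy-6,6-dimethyl-2-[(phenylsulfanyl)methyl]cyclohexa-2,4-dien-1-one, via vinylketene 8 (not isolated), via alkenylcyclobutenone 9 (not isolated), via dienylketene 10 (not isolated)
Conditions: 7 (1.3 equiv), PhMe (0.5 M), 80 → 90 °C, sealed tube, Ar
Reagents that add atoms: none
Why: Heating should open 4 by reversible 4π-electrocyclic cleavage of its C1–C4 bond to vinylketene 8; the nucleophilic carbon of 7 (the one carrying CH2SPh) adds to the ketene carbonyl carbon and [2+2] cycloaddition gives alkenylcyclobutenone 9, which opens again to dienylketene 10 and closes ring A by thermal disrotatory 6π-electrocyclization between the ketene carbon and the C(CH3)2 terminus. This is the cyclobutenone–alkoxyalkyne annulation (Danheiser benzannulation), here ending at the 2,4-cyclohexadienone because the newly bonded ring carbon carries two methyl groups and no hydrogen. The transient four-membered ring closes by ketene–alkyne [2+2] cycloaddition and ring A by 6π-electrocyclization; the product has no stereocenter, and the single stereocenter of racemic 9 is lost on ring opening. The step needs a regioselective [2+2], which the polarization of the ynol ether secures by placing the CH2SPh carbon next to the new carbonyl and the ethoxy carbon next to the former C2 of 4, giving the 1,3,5-oxygen pattern. It also needs capture of 8 faster than its dimerization or a 1,5-hydrogen shift from a methyl group, which excess 7 at high concentration and the reversibility of both ring openings should secure (only the dienylketene isomer with the alkenyl group cis to the ketene cyclizes; the other recloses).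

**Step 4**
Reactants: 11 3,5-diethoxy-6,6-dimethyl-2-[(phenylsulfanyl)methyl]cyclohexa-2,4-dien-1-one
Product: 12 3-hydroxy-4,4-dimethyl-2-[(phenylsulfanyl)methyl]cyclohex-2-ene-1,5-dione
Conditions: 2 M aq HCl, THF, 50 °C
Reagents that add atoms: water, O
Why: Acid hydrolysis of the vinylogous ester and of the dienol ether (enol ether hydrolysis) should unveil the β-triketone of ring A, the thioether being stable to dilute acid.

**Step 5**
Reactants: 12 3-hydroxy-4,4-dimethyl-2-[(phenylsulfanyl)methyl]cyclohex-2-ene-1,5-dione; 13 butanoyl chloride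
Product: 15 2-butanoyl-3,5-dihydroxy-4,4-dimethyl-6-[(phenylsulfanyl)methyl]cyclohexa-2,5-dien-1-one, via enol butanoate 14 (not isolated)
Conditions: 13 (1.1 equiv), Et3N (2.2 equiv), CH2Cl2, 0 °C; then 4-(dimethylamino)pyridine (0.2 equiv), rt
Reagents that add atoms: none
Why: O-acylation of the triketone enol followed by amine-catalysed O-to-C acyl migration (the standard C-acylation of cyclic 1,3-diones) should place the butanoyl group on the only unsubstituted ring carbon, where the product is held as a chelated, fully enolized triketone.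

**Step 6**
Reactants: 15 2-butanoyl-3,5-dihydroxy-4,4-dimethyl-6-[(phenylsulfanyl)methyl]cyclohexa-2,5-dien-1-one
Product: 16 2-[(benzenesulfonyl)methyl]-6-butanoyl-3,5-dihydroxy-4,4-dimethylcyclohexa-2,5-dien-1-one
Conditions: Oxone (2KHSO5·KHSO4·K2SO4, 1.5 equiv), MeOH–H2O, 0 °C → rt
Reagents that add atoms: potassium peroxymonosulfate (KHSO5), [K+].[O-]S(=O)(=O)OO
Why: Sulfide-to-sulfone oxidation should be chemoselective because the electron-poor, hydrogen-bonded triketone enol is a poor partner for the electrophilic oxidant in the acidic medium, and it turns the thioether into a sulfinate leaving group.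

**Step 7**
Reactants: 17 phloroglucinol; 13 butanoyl chloride
Product: 18 1-(2,4,6-trihydroxyphenyl)butan-1-one
Conditions: AlCl3 (3 equiv), PhNO2–CH2Cl2, 0 → 50 °C; aq HCl work-up
Reagents that add atoms: none
Why: Friedel–Crafts acylation of the symmetric triphenol should stop at the monoketone because the first acyl group deactivates the ring.

**Step 8**
Reactants: 16 2-[(benzenesulfonyl)methyl]-6-butanoyl-3,5-dihydroxy-4,4-dimethylcyclohexa-2,5-dien-1-one; 18 1-(2,4,6-trihydroxyphenyl)butan-1-one
Product: 20 2-butanoyl-6-[(3-butanoyl-2,4,6-trihydroxyphenyl)methyl]-3,5-dihydroxy-4,4-dimethylcyclohexa-2,5-dien-1-one, via methylene triketone 19 (not isolated)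
Conditions: 18 (3 equiv), Et3N (2.5 equiv), MeCN, 0 °C → rt; dilute aq HCl work-up
Reagents that add atoms: none
Why: Base-induced E1cB loss of benzenesulfinate from the triketone enolate should give the 2-methylene triketone (generated as quinone methides are from 2-sulfonylmethyl phenols), which the phenoxide of 18 captures at carbon by Michael addition and rearomatization; the two free positions of 18 are equivalent and its excess suppresses double alkylation.

**Step 9**
Reactants: 18 1-(2,4,6-trihydroxyphenyl)butan-1-one
Product: 21 1-(2,6-dihydroxy-4-methoxyphenyl)butan-1-one (desaspidinol)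
Conditions: Me2SO4 (1.0 equiv), K2CO3 (1.0 equiv), acetone, rt
Reagents that add atoms: dimethyl sulfate, COS(=O)(=O)OC
Why: Williamson O-methylation should be selective for the 4-hydroxyl because the two ortho hydroxyls are hydrogen-bonded to the ketone and less nucleophilic, as is usual for phloroacylophenones.

**Step 10**
Reactants: 20 2-butanoyl-6-[(3-butanoyl-2,4,6-trihydroxyphenyl)methyl]-3,5-dihydroxy-4,4-dimethylcyclohexa-2,5-dien-1-one; 21 1-(2,6-dihydroxy-4-methoxyphenyl)butan-1-one
Product: 24 2-butanoyl-6-[[3-butanoyl-5-[(3-butanoyl-2,4-dihydroxy-6-methoxyphenyl)methyl]-2,4,6-trihydroxyphenyl]methyl]-3,5-dihydroxy-4,4-dimethylcyclohexa-2,5-dien-1-one (CNP0178590.0), via Mannich base 22 (not isolated), via quinone methide 23 (not isolated)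
Conditions: Me2N=CH2+ I− (1.05 equiv), MeCN, rt; then 21 (3 equiv), 1,4-dioxane, 80 °C
Reagents that add atoms: N,N-dimethylmethyleneiminium iodide (Eschenmoser's salt), C=[N+](C)C.[I-]
Why: Aminomethylation (Mannich reaction) can only occur at the single free aromatic CH of ring B, and thermal loss of dimethylamine should give the ortho-quinone methide that one of the two equivalent free positions of excess 21 captures by Michael addition and rearomatization, completing the second methylene bridge.

**Compound list**
1 | isobutyryl chloride (2-methylpropanoyl chloride) | CC(C)C(Cl)=O | starting material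
2 | ethoxyacetylene (ethoxyethyne) | CCOC#C | starting material
3 | dimethylketene (2-methylprop-1-en-1-one) | CC(C)=C=O | intermediate
4 | 3-ethoxy-4,4-dimethylcyclobut-2-en-1-one | CCOC1=CC(=O)C1(C)C | intermediate
5 | chloromethyl phenyl sulfide | ClCSc1ccccc1 | starting material
6 | lithium ethoxyacetylide | [Li]C#COCC | intermediate
7 | [(3-ethoxyprop-2-yn-1-yl)sulfanyl]benzene | CCOC#CCSc1ccccc1 | intermediate
8 | 3-ethoxy-4-methylpenta-1,3-dien-1-one (vinylketene) | CCOC(C=C=O)=C(C)C | intermediate
9 | 3-ethoxy-4-(1-ethoxy-2-methylprop-1-en-1-yl)-2-[(phenylsulfanyl)methyl]cyclobut-2-en-1-one (racemic) | CCOC(=C(C)C)C1C(=O)C(CSc2ccccc2)=C1OCC | intermediate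
10 | (3E)-3,5-diethoxy-6-methyl-2-[(phenylsulfanyl)methyl]hepta-1,3,5-trien-1-one (dienylketene) | O=C=C(CSc1ccccc1)/C(OCC)=C\C(OCC)=C(C)C | intermediate
11 | 3,5-diethoxy-6,6-dimethyl-2-[(phenylsulfanyl)methyl]cyclohexa-2,4-dien-1-one | CCOC1=CC(OCC)=C(CSc2ccccc2)C(=O)C1(C)C | intermediate
12 | 3-hydroxy-4,4-dimethyl-2-[(phenylsulfanyl)methyl]cyclohex-2-ene-1,5-dione | CC1(C)C(=O)CC(=O)C(CSc2ccccc2)=C1O | intermediate
13 | butanoyl chloride | CCCC(Cl)=O | starting material
14 | 5-hydroxy-6,6-dimethyl-3-oxo-4-[(phenylsulfanyl)methyl]cyclohexa-1,4-dien-1-yl butanoate (one of the possible enol esters) | CCCC(=O)OC1=CC(=O)C(CSc2ccccc2)=C(O)C1(C)C | intermediate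
15 | 2-butanoyl-3,5-dihydroxy-4,4-dimethyl-6-[(phenylsulfanyl)methyl]cyclohexa-2,5-dien-1-one | CCCC(=O)C1=C(O)C(C)(C)C(O)=C(CSc2ccccc2)C1=O | intermediate
16 | 2-[(benzenesulfonyl)methyl]-6-butanoyl-3,5-dihydroxy-4,4-dimethylcyclohexa-2,5-dien-1-one | CCCC(=O)C1=C(O)C(C)(C)C(O)=C(CS(=O)(=O)c2ccccc2)C1=O | intermediate
17 | phloroglucinol (benzene-1,3,5-triol) | Oc1cc(O)cc(O)c1 | starting material
18 | 1-(2,4,6-trihydroxyphenyl)butan-1-one | CCCC(=O)c1c(O)cc(O)cc1O | intermediate
19 | 2-butanoyl-3-hydroxy-4,4-dimethyl-6-methylidenecyclohex-2-ene-1,5-dione | CCCC(=O)C1=C(O)C(C)(C)C(=O)C(=C)C1=O | intermediate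
20 | 2-butanoyl-6-[(3-butanoyl-2,4,6-trihydroxyphenyl)methyl]-3,5-dihydroxy-4,4-dimethylcyclohexa-2,5-dien-1-one | CCCC(=O)C1=C(O)C(C)(C)C(O)=C(Cc2c(O)cc(O)c(C(=O)CCC)c2O)C1=O | intermediate
21 | 1-(2,6-dihydroxy-4-methoxyphenyl)butan-1-one (desaspidinol) | CCCC(=O)c1c(O)cc(OC)cc1O | intermediate
22 | 2-butanoyl-6-[[3-butanoyl-5-[(dimethylamino)methyl]-2,4,6-trihydroxyphenyl]methyl]-3,5-dihydroxy-4,4-dimethylcyclohexa-2,5-dien-1-one | CCCC(=O)C1=C(O)C(C)(C)C(O)=C(Cc2c(O)c(CN(C)C)c(O)c(C(=O)CCC)c2O)C1=O | intermediate
23 | 2-butanoyl-6-[(5-butanoyl-2,6-dihydroxy-3-methylidene-4-oxocyclohexa-1,5-dien-1-yl)methyl]-3,5-dihydroxy-4,4-dimethylcyclohexa-2,5-dien-1-one | CCCC(=O)C1=C(O)C(C)(C)C(O)=C(CC2=C(O)C(=C)C(=O)C(C(=O)CCC)=C2O)C1=O | intermediate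
24 | 2-butanoyl-6-[[3-butanoyl-5-[(3-butanoyl-2,4-dihydroxy-6-methoxyphenyl)methyl]-2,4,6-trihydroxyphenyl]methyl]-3,5-dihydroxy-4,4-dimethylcyclohexa-2,5-dien-1-one (CNP0178590.0) | CCCC(=O)C1=C(O)C(C)(C)C(O)=C(Cc2c(O)c(Cc3c(OC)cc(O)c(C(=O)CCC)c3O)c(O)c(C(=O)CCC)c2O)C1=O | target

**Totals**
Total step count: 10. Longest linear sequence: 7 steps (1 → 3 → 4 → 5 → 6 → 8 → 10).

**Steps most likely to fail**

Step 3. The substituted ynol ether 7 may capture vinylketene 8 too slowly, so that 8 is lost by dimerization or by a 1,5-hydrogen shift from a methyl group, or 7 may lose ethylene thermally before it reacts. The fallback sets out from 4 and returns at 12; it carries no substituent on the alkyne and adds the bridging carbon after ring formation. Compound 4 would be heated with the unsubstituted ynol ether 2 (PhMe, 80 °C, sealed tube), which should follow the same cascade through 8, the alkenylcyclobutenone 3-ethoxy-4-(1-ethoxy-2-methylprop-1-en-1-yl)cyclobut-2-en-1-one F1 and the dienylketene (3E)-3,5-diethoxy-6-methylhepta-1,3,5-trien-1-one F2 to 3,5-diethoxy-6,6-dimethylcyclohexa-2,4-dien-1-one F3. Hydrolysis (2 M aq HCl, THF) should give filicinic acid F4. Three-component thiomethylation (aq CH2O, PhSH, Et3N cat., EtOH) through 2,2-dimethyl-4-methylidenecyclohexane-1,3,5-trione F5 and thia-Michael addition at one of the two equivalent ring carbons should then give 12.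

Step 10. Aminomethylation of the strongly acidic dimer 20 may be sluggish, and on heating the first bridge may undergo retro-Michael cleavage and exchange, while ring C may oligomerize. The fallback sets out from 21 and arrives at 24; it reverses the order of bridge formation so that the last bond is made with the single-site ring A electrophile. Compound 21 would be aminomethylated (Eschenmoser's salt, 1 equiv, MeCN) to 1-[3-[(dimethylamino)methyl]-2,6-dihydroxy-4-methoxyphenyl]butan-1-one F6. Heating F6 with excess 18 (1,4-dioxane, 80 °C) should give, through 2-butanoyl-3-hydroxy-5-methoxy-6-methylidenecyclohexa-2,4-dien-1-one F7, the B–C dimer 1-[3-[(3-butanoyl-2,4-dihydroxy-6-methoxyphenyl)methyl]-2,4,6-trihydroxyphenyl]butan-1-one F8. F8 would then be coupled with sulfone 16 under the conditions of step 8 (Et3N, MeCN), 19 being captured at the ring B position between two hydroxyls, which should be more nucleophilic than the ring C position next to the methoxy group.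

Step 8. Under base the liberated methylene triketone 19 may oligomerize or re-add sulfinate faster than it is captured at carbon, and the amine may trigger retro-Michael scrambling of the new bridge. The fallback sets out from 15 and returns at 20; it generates 19 thermally and without base. Compound 15 would be oxidized only to the sulfoxide (NaIO4, 1 equiv, MeOH–H2O, 0 °C), giving 2-[(benzenesulfinyl)methyl]-6-butanoyl-3,5-dihydroxy-4,4-dimethylcyclohexa-2,5-dien-1-one F9 (racemic at sulfur). Warming F9 with 18 (3 equiv) in THF at 50 °C should cause syn-elimination of benzenesulfenic acid from the keto tautomer, and the 19 so formed should be captured by 18 to give 20.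

**Further compounds**
F1 | step 3 | 3-ethoxy-4-(1-ethoxy-2-methylprop-1-en-1-yl)cyclobut-2-en-1-one (racemic) | CCOC(=C(C)C)C1C(=O)C=C1OCC
F2 | step 3 | (3E)-3,5-diethoxy-6-methylhepta-1,3,5-trien-1-one | O=C=C/C(OCC)=C\C(OCC)=C(C)C
F3 | step 3 | 3,5-diethoxy-6,6-dimethylcyclohexa-2,4-dien-1-one | CCOC1=CC(OCC)=CC(=O)C1(C)C
F4 | step 3 | 5-hydroxy-6,6-dimethylcyclohex-4-ene-1,3-dione (filicinic acid) | CC1(C)C(O)=CC(=O)CC1=O
F5 | step 3 | 2,2-dimethyl-4-methylidenecyclohexane-1,3,5-trione | CC1(C)C(=O)CC(=O)C(=C)C1=O
F6 | step 10 | 1-[3-[(dimethylamino)methyl]-2,6-dihydroxy-4-methoxyphenyl]butan-1-one | CCCC(=O)c1c(O)cc(OC)c(CN(C)C)c1O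
F7 | step 10 | 2-butanoyl-3-hydroxy-5-methoxy-6-methylidenecyclohexa-2,4-dien-1-one | CCCC(=O)C1=C(O)C=C(OC)C(=C)C1=O
F8 | step 10 | 1-[3-[(3-butanoyl-2,4-dihydroxy-6-methoxyphenyl)methyl]-2,4,6-trihydroxyphenyl]butan-1-one | CCCC(=O)c1c(O)cc(O)c(Cc2c(OC)cc(O)c(C(=O)CCC)c2O)c1O
F9 | step 8 | 2-[(benzenesulfinyl)methyl]-6-butanoyl-3,5-dihydroxy-4,4-dimethylcyclohexa-2,5-dien-1-one (racemic at sulfur) | CCCC(=O)C1=C(O)C(C)(C)C(O)=C(CS(=O)c2ccccc2)C1=O
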